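# Total synthesis proposal for CNP0086741.5 (compound 14)

## Analysis of the target

- **Skeleton.** The target is a 3-substituted isocoumarin.
  - Ring A is a pentasubstituted benzene (C4a, C5–Cl, C6–OH, C7–H, C8–OH, C8a).
  - Ring B is the fused 2-pyranone (C1=O, O2, C3, C4).
  - C3 carries an all-E butadiene bridge (C1'–C4') that ends at C2'' of ring C, an oxolane (O1'', C2''–C5'').
- **Stereocentres.** Ring C holds all three, (2''S,3''R,5''R).
  - The dienyl arm at C2'' and the methyl at C5'' are cis.
  - The C3'' hydroxyl is trans to both.
  - Along the chain C2''–C5'' the C3''–O and C5''–O bonds are 1,3-syn.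
- **Dienylic ether.** The O1''–C2'' bond is conjugated through C1'–C4' and C3=C4 with ring A. Acid can ionise it and scramble C2''.
- **Other sensitive groups.** The enol lactone of ring B is opened by hydroxide, alkoxide and amines. The tetraene is sensitive to light and electrophiles, which rules out a late electrophilic chlorination. The chlorine must also sit at C5 and not at C7.
- **What makes it hard.** No single ring is difficult. The difficulty is a stereotriad placed at the far end of a fragile polyene, next to a base-labile lactone and two phenols.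
- **The feature the route is built on.** The dienylic O1''–C2'' bond, the trans-vicinal C3''–OH and the 1,3-syn C5''–O bond together are the imprint of an E alkene C2''=C3''. That alkene would have been epoxidised on the face chosen by the C5'' carbinol and then opened at its dienylic end by that same oxygen.

## Retrosynthetic reasoning

**14 from 13.** The two aryl O–allyl bonds are cut last. The phenols must be masked during carbanion and oxidation chemistry. The unmasking has to be neutral, because 14 tolerates neither strong acid (O1''–C2'') nor strong base (ring B). Allyl ethers cleaved by zerovalent palladium meet this demand.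

**13 from 11 by way of 12 (key disconnection).**
- The O1''–C2'' bond and the C3''–O bond are both cut, which returns ring C to an E alkene and a free carbinol.
- The cut is placed here because O1''–C2'' is the only bond of ring C whose formation the neighbouring π system helps. The relative configuration of the triad is also exactly what a directed epoxidation followed by anti opening gives.
- Ring C and two of three stereocentres disappear. Compound 11 is an open-chain trienyl isocoumarin with one stereocentre.
- The forward step must pick one of six C=C bonds, pick one face of it, and close the ring with inversion through 12.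

**11 from 10.** The lactone bond C1–O2 is cut. The forward reaction is an enol lactonisation of a benzyl ketone onto the neighbouring ester. It needs no extra reagent atoms and extends the conjugation, which drives it.

**10 from 3 and 9.** The C4–C3 bond is cut between the benzylic carbon and the carbonyl carbon.
- This is the most convergent cut. It divides the molecule into ring A with its full substitution pattern (3) and the whole side chain (9).
- It uses the natural polarity of both halves: an ortho-toluate anion and a Weinreb amide.
- The forward reaction must favour 1,2-attack over attack along the polyene.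

**9 from 8, 8 from 6 and 7, 6 from 4 and 5.** The triene is cut at two C=C bonds. C4=C5 of 8 comes from a vinylogous Horner–Wadsworth–Emmons reaction of 6 with 7. C2=C3 of 6 comes from a cross-metathesis of 4 with 5. Both reactions are E-selective and tolerate the free hydroxyl, so the only stereocentre is bought with 4 and never protected.

**3 from 2, 2 from 1.** The O–allyl bonds and the C5–Cl bond are cut. Chlorine is introduced on the simple resorcylate 1, before any alkene exists. The electrophile then has only the arene to attack.

## Alternatives that were turned down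

**Alternative 1:** (the textbook cut) The C2'–C3' single bond in the middle of the diene is cut. The forward key step is a Suzuki–Miyaura coupling of the iodovinyl isocoumarin A1 with the oxolanyl vinylboronate A2.
- The coupling makes one sp2–sp2 bond and nothing else: no ring and no stereocentre.
- All three stereocentres would have to be built beforehand into A2. Its most direct source is 2-deoxy-L-ribose A3, the unnatural antipode.
- The anomeric carbon of A3 has to become the methyl-bearing C5'' with cis selectivity, yet no neighbouring group at C4'' is there to steer it.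
- The terminal carbon of A3 must be oxidised and homologated to a vinyl metal, and C3''–OH must be masked and unmasked.
- A1 needs a separate route about as long as that to 11. Two multi-step fragments for one non-stereogenic bond is poor step economy.

**Alternative 2:** Ring A is cut at C4a–C5 and C8–C8a. The forward key step is a Diels–Alder reaction of the chlorinated bis(silyloxy)diene A4 with the ester-bearing triple bond of the dienediynoate A5. Aromatisation would give the alkynyl resorcylate A6, and a 6-endo-dig closure would then form ring B. The chlorine would be placed by construction.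
- The terminal chlorine of A4 lowers the energy of the diene HOMO and hinders its nucleophilic end. The cycloaddition would therefore need long heating.
- A5 is a dienediyne prone to polymerisation. It also offers a second triple bond and its own diene as competing partners.
- The closure of ring B has a 5-exo competitor.
- Ring C with all its stereocentres must still be made first, so the hardest part of the problem is untouched.

**Alternative 3:** Ring A is cut at the same two bonds in the polar sense, and ring B is taken from a 2-pyranone. The forward key step is a Michael–Dieckmann annulation of the Staunton–Weinreb type. The γ-anion of the chloro methoxy crotonate A8 would add to C4 of the 4-methoxy-2-pyranone A7 and give the isocoumarin A9.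
- The C6 oxygen emerges as a non-chelated aryl methyl ether. Its cleavage needs boron trihalide-type Lewis acids or hot thiolate, and neither spares the dienylic O1''–C2'' bond or ring B.
- The anion of A8 is also an allylic chloride and can alkylate itself.
- A7 offers further acceptor positions along its dienyl arm.
- Ring C again has to be finished in advance.

Key step: step 8

Assumption: the SMILES is read as (2''S,3''R,5''R) with both diene bonds E; compounds 1, 4 (enantiopure), 5 and 7 are taken as catalogue chemicals.

## Route

Step 1
Reactants: 1 methyl 2,4-dihydroxy-6-methylbenzoate (methyl orsellinate)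
Product: 2 methyl 3-chloro-4,6-dihydroxy-2-methylbenzoate
Conditions: SO2Cl2 (1.05 equiv), Et2O/CH2Cl2, 0 °C to rt
Reagents that add atoms: sulfuryl chloride, O=S(=O)(Cl)Cl
Why: Electrophilic aromatic chlorination; C5 of 1 is para to the chelated hydroxyl and ortho to the free one, and it is less shielded than C3, which lies between two oxygens, so it is the usual site of attack in 6-alkyl-β-resorcylates. One equivalent of reagent at low temperature limits dichlorination, and no alkene is present yet.

Step 2
Reactants: 2 methyl 3-chloro-4,6-dihydroxy-2-methylbenzoate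
Product: 3 methyl 3-chloro-2-methyl-4,6-bis(prop-2-enyloxy)benzoate
Conditions: allyl bromide (2.5 equiv), K2CO3 (3 equiv), DMF, 60 °C
Reagents that add atoms: allyl bromide, C=CCBr
Why: Williamson ether synthesis; warming brings the chelated hydroxyl to reaction as well. Allyl ethers withstand amide bases, DBU and peroxide and leave at the end under neutral conditions.

Step 3
Reactants: 4 (2R)-pent-4-en-2-ol; 5 (E)-but-2-enal (crotonaldehyde)
Product: 6 (2E,5R)-5-hydroxyhex-2-enal
Conditions: 5 (5 equiv), second-generation Hoveyda–Grubbs catalyst (2 mol %), CH2Cl2, 40 °C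
Reagents that add atoms: none
Why: Olefin cross-metathesis of a terminal alkene with an enal, driven by loss of a volatile alkene and E-selective under thermodynamic control. The free homoallylic hydroxyl is tolerated and the stereocentre is not involved.

Step 4
Reactants: 6 (2E,5R)-5-hydroxyhex-2-enal; 7 ethyl (E)-4-(diethoxyphosphoryl)but-2-enoate (triethyl 4-phosphonocrotonate)
Product: 8 ethyl (2E,4E,6E,9R)-9-hydroxydeca-2,4,6-trienoate
Conditions: 7 (1.3 equiv), LiN(SiMe3)2 (1.25 equiv), THF, −78 °C; then 6, −78 to 0 °C
Reagents that add atoms: none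
Why: Vinylogous Horner–Wadsworth–Emmons olefination; the stabilised allyl phosphonate anion reacts at the carbon next to phosphorus and gives the new C4=C5 bond E. The anion is too weak a base to be quenched by the alcohol.

Step 5
Reactants: 8 ethyl (2E,4E,6E,9R)-9-hydroxydeca-2,4,6-trienoate
Product: 9 (2E,4E,6E,9R)-9-hydroxy-N-methoxy-N-methyldeca-2,4,6-trienamide
Conditions: MeNH(OMe)·HCl (3 equiv), i-PrMgCl (7 equiv), THF, −20 to 0 °C; aq NH4Cl
Reagents that add atoms: N,O-dimethylhydroxylamine hydrochloride, CNOC.Cl
Why: Ester aminolysis by the chloromagnesium amide (Weinreb amide synthesis), which attacks unsaturated esters at the carbonyl carbon. One further equivalent of Grignard reagent takes up the hydroxyl proton.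

Step 6
Reactants: 3 methyl 3-chloro-2-methyl-4,6-bis(prop-2-enyloxy)benzoate; 9 (2E,4E,6E,9R)-9-hydroxy-N-methoxy-N-methyldeca-2,4,6-trienamide
Product: 10 methyl 3-chloro-2-[(3E,5E,7E,10R)-10-hydroxy-2-oxoundeca-3,5,7-trienyl]-4,6-bis(prop-2-enyloxy)benzoate
Conditions: 3 (1.3 equiv), LiN(i-Pr)2 (2.4 equiv), THF, −78 °C, 15 min; then 9 (1.0 equiv), −78 °C, 20 min; aq NH4Cl
Reagents that add atoms: none
Why: Lateral lithiation of the ortho-toluate and acylation by a Weinreb amide; lithium chelation directs the benzylic anion to the carbonyl carbon. The stable tetrahedral chelate prevents a second addition and hides the acidic ketone until the quench. The surplus base takes the hydroxyl proton of 9, and short contact at −78 °C limits deprotonation at C8.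

Step 7
Reactants: 10 methyl 3-chloro-2-[(3E,5E,7E,10R)-10-hydroxy-2-oxoundeca-3,5,7-trienyl]-4,6-bis(prop-2-enyloxy)benzoate
Product: 11 5-chloro-3-[(1E,3E,5E,8R)-8-hydroxynona-1,3,5-trienyl]-6,8-bis(prop-2-enyloxy)isochromen-1-one
Conditions: DBU (0.3 equiv), 4 Å MS, toluene, rt to 45 °C, dark
Reagents that add atoms: none
Why: Enol lactonisation; DBU enolises the doubly activated benzylic ketone and the enolate oxygen attacks the neighbouring ester (6-exo-trig) to close ring B. The sieves bind the liberated alcohol, and the gain of a fully conjugated tetraene–arene system drives the closure.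

Step 8
Reactants: 11 5-chloro-3-[(1E,3E,5E,8R)-8-hydroxynona-1,3,5-trienyl]-6,8-bis(prop-2-enyloxy)isochromen-1-one
Product: 13 5-chloro-3-{(1E,3E)-4-[(2S,3R,5R)-3-hydroxy-5-methyloxolan-2-yl]buta-1,3-dienyl}-6,8-bis(prop-2-enyloxy)isochromen-1-one, via dienyl epoxide 12 (not isolated)
Conditions: VO(acac)2 (10 mol %), t-BuOOH (5.5 M in decane, 1.2 equiv), 4 Å MS, CH2Cl2, 0 °C to rt, dark; then CSA (5 mol %), −20 to 0 °C; Et3N
Reagents that add atoms: tert-butyl hydroperoxide, CC(C)(C)OO
Why: The C8' hydroxyl of 11 exchanges onto the pentavalent vanadium tert-butylperoxo complex, and the bound peroxide is delivered through a chair-like six-membered array to the only alkene within reach, C5'=C6'; this is the vanadium-catalysed hydroxyl-directed epoxidation of homoallylic alcohols. With the C9' methyl equatorial in that array, oxygen arrives on the face that makes the new C6'–O bond 1,3-syn to the carbinol C–O bond, which fixes the future C3'' as R, and the E geometry makes 12 the trans (5'R,6'R) epoxide. Acid (the vanadium Lewis acid, completed by catalytic CSA) then loosens the dienylic C5'–O bond, whose developing charge is spread over C1'–C4' and C3=C4, and the same hydroxyl attacks C5' from the rear; the closest known type is the alkenyl-activated endo opening of hydroxy epoxides. Ring C closes in the 5-endo-tet mode, because the 4-exo attack at C6' is strained and has no electronic help. Inversion at C5' gives C2'' as S, trans to the C3'' hydroxyl and cis to the C5'' methyl, and C5'' itself is never touched. The step needs site selectivity among six C=C bonds (secured by the tether length), face selectivity (secured by the C8' stereocentre) and freedom from over-oxidation (in 13 the new hydroxyl is trans to the dienyl arm on a five-membered ring and cannot reach it). Anhydrous medium and sieves keep external nucleophiles away from the delocalised positive charge.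

Step 9
Reactants: 13 5-chloro-3-{(1E,3E)-4-[(2S,3R,5R)-3-hydroxy-5-methyloxolan-2-yl]buta-1,3-dienyl}-6,8-bis(prop-2-enyloxy)isochromen-1-one
Product: 14 5-chloro-6,8-dihydroxy-3-{(1E,3E)-4-[(2S,3R,5R)-3-hydroxy-5-methyloxolan-2-yl]buta-1,3-dienyl}isochromen-1-one (target)
Conditions: Pd(PPh3)4 (5 mol %), PhNHMe (4 equiv), THF, rt, dark
Reagents that add atoms: none
Why: Tsuji–Trost deallylation; the electron-poor phenoxides of ring A are good leaving groups for zerovalent palladium, whereas the alkyl ether O1''–C2'' is not ionised in a neutral medium. N-Methylaniline traps the allyl units but is too weak a nucleophile to open ring B.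

## Compound list

1 | methyl 2,4-dihydroxy-6-methylbenzoate (methyl orsellinate) | COC(=O)c1c(C)cc(O)cc1O | starting material
2 | methyl 3-chloro-4,6-dihydroxy-2-methylbenzoate | COC(=O)c1c(C)c(Cl)c(O)cc1O | intermediate
3 | methyl 3-chloro-2-methyl-4,6-bis(prop-2-enyloxy)benzoate | COC(=O)c1c(C)c(Cl)c(OCC=C)cc1OCC=C | intermediate
4 | (2R)-pent-4-en-2-ol | C[C@@H](O)CC=C | starting material
5 | (E)-but-2-enal (crotonaldehyde) | C/C=C/C=O | starting material
6 | (2E,5R)-5-hydroxyhex-2-enal | C[C@@H](O)C/C=C/C=O | intermediate
7 | ethyl (E)-4-(diethoxyphosphoryl)but-2-enoate (triethyl 4-phosphonocrotonate) | CCOC(=O)/C=C/CP(=O)(OCC)OCC | starting material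
8 | ethyl (2E,4E,6E,9R)-9-hydroxydeca-2,4,6-trienoate | C[C@@H](O)C/C=C/C=C/C=C/C(=O)OCC | intermediate
9 | (2E,4E,6E,9R)-9-hydroxy-N-methoxy-N-methyldeca-2,4,6-trienamide | C[C@@H](O)C/C=C/C=C/C=C/C(=O)N(C)OC | intermediate
10 | methyl 3-chloro-2-[(3E,5E,7E,10R)-10-hydroxy-2-oxoundeca-3,5,7-trienyl]-4,6-bis(prop-2-enyloxy)benzoate | C[C@@H](O)C/C=C/C=C/C=C/C(=O)Cc1c(Cl)c(OCC=C)cc(OCC=C)c1C(=O)OC | intermediate
11 | 5-chloro-3-[(1E,3E,5E,8R)-8-hydroxynona-1,3,5-trienyl]-6,8-bis(prop-2-enyloxy)isochromen-1-one | C[C@@H](O)C/C=C/C=C/C=C/c1cc2c(Cl)c(OCC=C)cc(OCC=C)c2c(=O)o1 | intermediate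
12 | 5-chloro-3-[(1E,3E)-4-{(2R,3R)-3-[(2R)-2-hydroxypropyl]oxiran-2-yl}buta-1,3-dienyl]-6,8-bis(prop-2-enyloxy)isochromen-1-one | C[C@@H](O)C[C@H]1O[C@@H]1/C=C/C=C/c2cc3c(Cl)c(OCC=C)cc(OCC=C)c3c(=O)o2 | intermediate
13 | 5-chloro-3-{(1E,3E)-4-[(2S,3R,5R)-3-hydroxy-5-methyloxolan-2-yl]buta-1,3-dienyl}-6,8-bis(prop-2-enyloxy)isochromen-1-one | C[C@@H]1C[C@@H](O)[C@H](/C=C/C=C/c2cc3c(Cl)c(OCC=C)cc(OCC=C)c3c(=O)o2)O1 | intermediate
14 | 5-chloro-6,8-dihydroxy-3-{(1E,3E)-4-[(2S,3R,5R)-3-hydroxy-5-methyloxolan-2-yl]buta-1,3-dienyl}isochromen-1-one | C[C@@H]1C[C@@H](O)[C@H](/C=C/C=C/c2cc3c(Cl)c(O)cc(O)c3c(=O)o2)O1 | target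

## Step count and least certain steps

Total step count: 9. Longest linear sequence: 7 steps (4 → 6 → 8 → 9 → 10 → 11 → 13 → 14).

**Step 8 (key step).**
- The most likely failure is poor facial selectivity. An E alkene whose only stereocentre lies at the carbinol leaves a small energy gap between the two chair-like arrays. A C2-symmetric bishydroxamic acid ligand on vanadium, used in its matched sense, could widen the gap.
- The second danger is ionisation of the dienyl epoxide ahead of ring closure. This could cause loss of inversion at C5', capture of the delocalised cation by peroxide or alcohol at remote positions, or a hydride shift to a carbonyl group.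
- The fallback sets out from 8 and comes back at 13. It builds ring C before the union, on an electron-poor ester and under reagent control.
- A Shi epoxidation of 8 is used, with the ketone derived from D-fructose, KHSO5 (as Oxone) and K2CO3 buffer at 0 °C. This ketone delivers oxygen to E alkenes in the (R,R) sense. It should attack the C6=C7 bond, the one most remote from the ester, and give the epoxy dienoate F1.
- The ester holds back ionisation, so catalytic CSA should close F1 with clean inversion to the oxolane dienoate F2.
- Aminolysis as in step 5 gives the Weinreb amide F3, acylation of the anion of 3 as in step 6 gives the keto ester F4, and DBU as in step 7 gives 13.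

**Step 6.**
- The soft benzylic anion may add along the polyene instead of to the carbonyl group.
- The surplus amide base may deprotonate C8 of 9 and deconjugate the triene.
- The anion may condense with the ester of a second molecule of 3.
- The fallback sets out from 3 and 6 and comes back at 11. It joins the polyene by olefination, so the anion meets only a saturated acyl donor.
- The anion of 3 is acylated with 2-chloro-N-methoxy-N-methylacetamide to the chloroketone F5. This is closed with catalytic p-TsOH in warm toluene to the chloromethyl isocoumarin F6. No base is used, to avoid a Favorskii-type loss of chloride.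
- An Arbuzov reaction of F6 with triethyl phosphite gives the phosphonate F7.
- In parallel, 6 is homologated by a Wittig reaction with (triphenylphosphoranylidene)acetaldehyde to the dienal F8.
- A Horner–Wadsworth–Emmons reaction of F7 with F8 (LiN(SiMe3)2, THF) gives 11.

**Step 7.**
- The hindered, electron-rich ester is a poor acyl donor and the liberated alcohol can reopen ring B, so the closure may stall.
- Long contact with base may scramble the geometry or the position of the triene.
- The fallback sets out from 10 and comes back at 11. It frees the carboxyl group instead of attacking the ester.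
- SN2 demethylation at the ester methyl with LiI in refluxing ethyl acetate gives the keto acid F9. This dehydrates to 11 with catalytic p-TsOH over sieves.

**Step 9.**
- Once the acidic phenols are free, zerovalent palladium may ionise the O1''–C2'' bond. This would epimerise C2'' or let the amine capture the chain.
- A palladium hydride may add to the diene.
- The fallback sets out from 11 and comes back at 14. It moves the palladium step in front of the key step and ends with fluoride.
- Deallylation of 11 under the conditions of step 9 gives the trienyl bisphenol F10.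
- TBSCl and Et3N in CH2Cl2 silylate only the acidic phenols and give the bis(silyl ether) F11.
- The conditions of step 8 lead through the silylated dienyl epoxide F12 to the silylated oxolane F13. Et3N·3HF in THF then releases 14.

**Step 4.**
- E selectivity at the new C4=C5 bond may be incomplete, and the base may enolise the enal.
- The fallback sets out from 6 and comes back at 9, and it fixes the geometry by a stereoretentive coupling.
- A Takai olefination of 6 (CrCl2, CHI3, THF) gives the dienyl iodide F14.
- A Heck reaction of F14 with N-methoxy-N-methylacrylamide (Pd(OAc)2, K2CO3, Bu4NCl, DMF) gives 9 directly.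

## Further compounds

F1 | step 8 | ethyl (2E,4E)-5-{(2R,3R)-3-[(2R)-2-hydroxypropyl]oxiran-2-yl}penta-2,4-dienoate | C[C@@H](O)C[C@H]1O[C@@H]1/C=C/C=C/C(=O)OCC
F2 | step 8 | ethyl (2E,4E)-5-[(2S,3R,5R)-3-hydroxy-5-methyloxolan-2-yl]penta-2,4-dienoate | C[C@@H]1C[C@@H](O)[C@H](/C=C/C=C/C(=O)OCC)O1
F3 | step 8 | (2E,4E)-5-[(2S,3R,5R)-3-hydroxy-5-methyloxolan-2-yl]-N-methoxy-N-methylpenta-2,4-dienamide | C[C@@H]1C[C@@H](O)[C@H](/C=C/C=C/C(=O)N(C)OC)O1
F4 | step 8 | methyl 3-chloro-2-{(3E,5E)-6-[(2S,3R,5R)-3-hydroxy-5-methyloxolan-2-yl]-2-oxohexa-3,5-dienyl}-4,6-bis(prop-2-enyloxy)benzoate | C[C@@H]1C[C@@H](O)[C@H](/C=C/C=C/C(=O)Cc2c(Cl)c(OCC=C)cc(OCC=C)c2C(=O)OC)O1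
F5 | step 6 | methyl 3-chloro-2-(3-chloro-2-oxopropyl)-4,6-bis(prop-2-enyloxy)benzoate | COC(=O)c1c(CC(=O)CCl)c(Cl)c(OCC=C)cc1OCC=C
F6 | step 6 | 5-chloro-3-(chloromethyl)-6,8-bis(prop-2-enyloxy)isochromen-1-one | ClCc1cc2c(Cl)c(OCC=C)cc(OCC=C)c2c(=O)o1
F7 | step 6 | diethyl {[5-chloro-1-oxo-6,8-bis(prop-2-enyloxy)isochromen-3-yl]methyl}phosphonate | CCOP(=O)(Cc1cc2c(Cl)c(OCC=C)cc(OCC=C)c2c(=O)o1)OCC
F8 | step 6 | (2E,4E,7R)-7-hydroxyocta-2,4-dienal | C[C@@H](O)C/C=C/C=C/C=O
F9 | step 7 | 3-chloro-2-[(3E,5E,7E,10R)-10-hydroxy-2-oxoundeca-3,5,7-trienyl]-4,6-bis(prop-2-enyloxy)benzoic acid | C[C@@H](O)C/C=C/C=C/C=C/C(=O)Cc1c(Cl)c(OCC=C)cc(OCC=C)c1C(=O)O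
F10 | step 9 | 5-chloro-6,8-dihydroxy-3-[(1E,3E,5E,8R)-8-hydroxynona-1,3,5-trienyl]isochromen-1-one | C[C@@H](O)C/C=C/C=C/C=C/c1cc2c(Cl)c(O)cc(O)c2c(=O)o1
F11 | step 9 | 6,8-bis(tert-butyldimethylsilyloxy)-5-chloro-3-[(1E,3E,5E,8R)-8-hydroxynona-1,3,5-trienyl]isochromen-1-one | C[C@@H](O)C/C=C/C=C/C=C/c1cc2c(Cl)c(O[Si](C)(C)C(C)(C)C)cc(O[Si](C)(C)C(C)(C)C)c2c(=O)o1
F12 | step 9 | 6,8-bis(tert-butyldimethylsilyloxy)-5-chloro-3-[(1E,3E)-4-{(2R,3R)-3-[(2R)-2-hydroxypropyl]oxiran-2-yl}buta-1,3-dienyl]isochromen-1-one | C[C@@H](O)C[C@H]1O[C@@H]1/C=C/C=C/c2cc3c(Cl)c(O[Si](C)(C)C(C)(C)C)cc(O[Si](C)(C)C(C)(C)C)c3c(=O)o2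
F13 | step 9 | 6,8-bis(tert-butyldimethylsilyloxy)-5-chloro-3-{(1E,3E)-4-[(2S,3R,5R)-3-hydroxy-5-methyloxolan-2-yl]buta-1,3-dienyl}isochromen-1-one | C[C@@H]1C[C@@H](O)[C@H](/C=C/C=C/c2cc3c(Cl)c(O[Si](C)(C)C(C)(C)C)cc(O[Si](C)(C)C(C)(C)C)c3c(=O)o2)O1
F14 | step 4 | (2R,4E,6E)-7-iodohepta-4,6-dien-2-ol | C[C@@H](O)C/C=C/C=C/I
A1 | alternative 1 | 5-chloro-3-[(E)-2-iodoethenyl]-6,8-bis(prop-2-enyloxy)isochromen-1-one | I/C=C/c1cc2c(Cl)c(OCC=C)cc(OCC=C)c2c(=O)o1
A2 | alternative 1 | 2-{(E)-2-[(2S,3R,5R)-3-(tert-butyldimethylsilyloxy)-5-methyloxolan-2-yl]ethenyl}-4,4,5,5-tetramethyl-1,3,2-dioxaborolane | C[C@@H]1C[C@@H](O[Si](C)(C)C(C)(C)C)[C@H](/C=C/B2OC(C)(C)C(C)(C)O2)O1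
A3 | alternative 1 | 2-deoxy-L-ribose, (3R,4S)-3,4,5-trihydroxypentanal | O=CC[C@@H](O)[C@@H](O)CO
A4 | alternative 2 | 4-chloro-1-methoxy-1,3-bis(trimethylsilyloxy)buta-1,3-diene | COC(O[Si](C)(C)C)=CC(O[Si](C)(C)C)=CCl
A5 | alternative 2 | methyl (6E,8E)-9-[(2S,3R,5R)-3-(tert-butyldimethylsilyloxy)-5-methyloxolan-2-yl]nona-6,8-diene-2,4-diynoate | C[C@@H]1C[C@@H](O[Si](C)(C)C(C)(C)C)[C@H](/C=C/C=C/C#CC#CC(=O)OC)O1
A6 | alternative 2 | methyl 2-{(3E,5E)-6-[(2S,3R,5R)-3-(tert-butyldimethylsilyloxy)-5-methyloxolan-2-yl]hexa-3,5-dien-1-ynyl}-3-chloro-4,6-dihydroxybenzoate | C[C@@H]1C[C@@H](O[Si](C)(C)C(C)(C)C)[C@H](/C=C/C=C/C#Cc2c(Cl)c(O)cc(O)c2C(=O)OC)O1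
A7 | alternative 3 | 6-{(1E,3E)-4-[(2S,3R,5R)-3-(tert-butyldimethylsilyloxy)-5-methyloxolan-2-yl]buta-1,3-dienyl}-4-methoxypyran-2-one | C[C@@H]1C[C@@H](O[Si](C)(C)C(C)(C)C)[C@H](/C=C/C=C/c2cc(OC)cc(=O)o2)O1
A8 | alternative 3 | methyl (E)-4-chloro-3-methoxybut-2-enoate | COC(=O)/C=C(/OC)CCl
A9 | alternative 3 | 3-{(1E,3E)-4-[(2S,3R,5R)-3-(tert-butyldimethylsilyloxy)-5-methyloxolan-2-yl]buta-1,3-dienyl}-5-chloro-8-hydroxy-6-methoxyisochromen-1-one | C[C@@H]1C[C@@H](O[Si](C)(C)C(C)(C)C)[C@H](/C=C/C=C/c2cc3c(Cl)c(OC)cc(O)c3c(=O)o2)O1
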